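The readings are calculated for an exercise.

An easy step first: on a logarithmic scale, a fall of J by a factor of 10 is one decade, and counting decades needs no integral.

in all of them: J 20 mM (in portions, 4)
- ochre: E 20 mM; run made earlier; portions every 10 h
- grey: E 88 mM; run made earlier; portions every 10 h
- north-west: E 60.0 mM; the portions of J follow each other after 10 h, the first at the start; time 40 h
- north: E 16.0 mM; the portions of J follow each other after 10 h, the first at the start; time 40 h
- west: E 24.0 mM; the portions of J follow each other after 10 h, the first at the start; time 40 h

- ochre (time / h: G / %, D / %, J / %): 2.00: 1.9, 1.0, 21.8; 5.00: 3.9, 1.2, 20.0; 10.0: 6.2, 1.1, 14.8; 15.0: 11.4, 2.6, 31.0; 20.0: 12.9, 3.2, 26.9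
- grey (time / h: G / %, D / %, J / %): 1.50: 6.1, 1.5, 18.4; 3.00: 7.5, 2.9, 11.6; 6.00: 6.2, 2.8, 6.8; 10.0: 2.5, 2.5, 2.2; 20.0: 6.0, 1.3, 4.3

(each reading ± 0.5 percentage points)

- the numbers in the tables scatter by 0.5 percentage points (one standard deviation)

* which of these holds the largest part of the J at the end of north-west (Q / G / J / D)
* which of these holds the largest part of the J at the end of north (Q / G / J / D)
* which of these holds the largest part of the J at the end of west (Q / G / J / D)
* final G in north, as a percentage of the J charged

I read the J column of the grey run first. Between 1.50 h and 10.0 h, with no portion added, J went from 18.4% to 2.2%, which is 0.922 decades. E was charged at 88 mM, well above the whole J charge, so I treated the fall as pseudo-first-order. With E taken at its charge, that gave 48.7 M·min for the decade dose, the concentration of E times the time that takes J down one decade. The ochre rows from 2.00 h to 10.0 h gave 57.1 M·min. Both figures are readings with a scatter of 0.5 percentage points, and I kept the grey one, from the run with more E.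

In north, E is the limiting reagent, charged below J, and it falls as it is used. I guessed it at half its charge throughout. Each interval then left J a factor 0.797, and the portions, the first standing 4 intervals and each later one an interval less, left 58.5% of the J charged.

The forecast named Q for north-west, J for north and J for west, with final G in north at 24%. For north it said “E runs low, giving roughly J 58, G 24, Q 16”.

In the same order the flasks gave Q, J and J, and final G in north was 22.4%.

    J + E → G + Z (k = 2.70 L mol⁻¹ h⁻¹)
    E + G → D + Z (k = 4.30 L mol⁻¹ h⁻¹)
    E + D → Q + Z (k = 6.00 L mol⁻¹ h⁻¹)
    D + Z → L (k = 22.0 L mol⁻¹ h⁻¹)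
    D ⇌ X (K = 2.90, k = 0.0140 h⁻¹)

North had not come to rest at 40 h. Its last interval began with J at 44.2% plus a quarter of the charge, and the mean of E at the two ends of that interval was 5.21 mM. The decade dose then gave final J at 59.7%, and north held 60.4%. E still stood at 23.8% of its charge. By 400 h it was 0%, with J at 49.4% and G at 25.6%. North also held L, 10.5% at 40.0 h, yet the reaction of D with Z that makes it made no difference to G there.

For the neighbour of north with E at 6.4 mM, the same half-charge guess gave J at 80.1%. The computed flask ended with J at 80.4% and G at 15.3%.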